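**Assumption:** the SMILES is read as (13S)-6β-acetoxy-9α,13;15,16-diepoxylabd-14-ene of the normal labdane series (5α-H, 10β-methyl, 8α-methyl, 9α-O); (+)-larixol and furan-3-ylmethanol are taken as commercial. Labdane numbering is used throughout.

## Retrosynthetic overview

1. Target 13 ⇒ furyl carbinol 12 by breaking the spiro C13–O9 bond; a light-driven cobalt-hydride dearomative hydroalkoxylation of the furan closes the oxolane ring and creates the dihydrofuran in the last step.
2. 12 ⇒ 6α,9α-diol 9 (C6 inverted by oxidation and α-face hydride reduction, then acetylation).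
3. 9 ⇒ spiro-epoxide 5 + furylmethyl Grignard 8 (C11–C12 bond); 5 comes from exocyclic alkene 4 by α-face epoxidation (sets C9).
4. 4 ⇒ (+)-larixol 1 by side-chain degradation: permanganate cleavage, radical hydrogenation (sets C8), Norrish type 2 cleavage.
5. Ring order: rings A and B bought (larixol), furan bought, oxolane and dihydrofuran rings formed together in step 10.

## Route

Step 1
Reactants: 1 (+)-larixol, (13S)-labda-8(17),14-diene-6α,13-diol
Product: 2 6α-hydroxy-14,15-dinorlabd-8(17)-en-13-one
Conditions: KMnO4 (4 equiv), MgSO4, acetone–H2O, 0 °C to rt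
Reagents that add atoms: none
Why: Permanganate dihydroxylates the unhindered vinyl group and cleaves the resulting 13,14,15-triol down to the C13 methyl ketone (the classical oxidative degradation of larixol, manool and sclareol side chains), while the hindered exocyclic methylene and the 6α-hydroxyl survive under buffered conditions; no ring stereocenter is touched.

Step 2
Reactants: 2 6α-hydroxy-14,15-dinorlabd-8(17)-en-13-one
Product: 3 6α-hydroxy-14,15-dinorlabdan-13-one (C8 methyl α and equatorial, 8β-H)
Conditions: Mn(dpm)3 (10 mol %), PhSiH3, t-BuOOH, i-PrOH, 22 °C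
Reagents that add atoms: none
Why: Radical hydrogen-atom-transfer hydrogenation adds H• to C17, and the tertiary C8 radical is quenched under thermodynamic stereocontrol so that the new methyl is equatorial (8α), away from the axial C20 methyl; C8 is thus set by C10, whereas surface hydrogenation would deliver H2 from the α face and give the axial 8β-methyl epimer.

Step 3
Reactants: 3 6α-hydroxy-14,15-dinorlabdan-13-one (C8 methyl α)
Product: 4 12,13,14,15,16-pentanorlabd-9(11)-en-6α-ol (drim-9(11)-en-6α-ol; exocyclic CH2 on C9, C8 methyl α)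
Conditions: hν (medium-pressure Hg lamp, Pyrex, λ > 290 nm), degassed n-hexane, rt
Reagents that add atoms: none
Why: Norrish type 2 cleavage: the excited methyl ketone abstracts the γ-hydrogen at C9 through a six-membered transition state and the 1,4-biradical fragments across C11–C12 to the 9(11)-alkene and acetone enol, as known for sclareol- and larixol-derived methyl ketones; C8 is not involved.

Step 4
Reactants: 4 12,13,14,15,16-pentanorlabd-9(11)-en-6α-ol
Product: 5 9α,11-epoxy-12,13,14,15,16-pentanorlabdan-6α-ol (spiro-oxirane on C9, O α and axial, CH2 β and equatorial)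
Conditions: m-CPBA, NaHCO3, CH2Cl2, 0 °C
Reagents that add atoms: m-chloroperbenzoic acid, OOC(=O)c1cccc(Cl)c1
Why: Prilezhaev epoxidation: the peracid attacks the exocyclic alkene from the α face, anti to the axial C20 methyl that shields the β face, so oxygen ends axial (9α) and C11 equatorial; C9 is set by C10.

Step 5
Reactants: 6 furan-3-ylmethanol
Product: 7 3-(chloromethyl)furan
Conditions: SOCl2, pyridine, Et2O, 0 °C
Reagents that add atoms: thionyl chloride, O=S(Cl)Cl
Why: Standard conversion of a primary heterobenzylic alcohol into the chloride through the chlorosulfite (SN2).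

Step 6
Reactants: 5 9α,11-epoxy-12,13,14,15,16-pentanorlabdan-6α-ol; 7 3-(chloromethyl)furan
Product: 9 15,16-epoxylabda-13(16),14-diene-6α,9α-diol, via (furan-3-yl)methylmagnesium chloride 8 (not isolated)
Conditions: 7 (3 equiv), Mg, THF, 0 °C; then 5, CuI (10 mol %), THF, −30 to 0 °C; aq NH4Cl
Reagents that add atoms: none
Why: Copper-catalysed SN2 opening of the spiro-epoxide at its CH2 terminus (C11) by the furylmethyl Grignard forms C11–C12 and leaves the C9–O bond, hence the 9α configuration, untouched; one equivalent of Grignard is consumed by the 6-OH.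

Step 7
Reactants: 9 15,16-epoxylabda-13(16),14-diene-6α,9α-diol
Product: 10 9α-hydroxy-15,16-epoxylabda-13(16),14-dien-6-one
Conditions: Dess–Martin periodinane, NaHCO3, CH2Cl2, 0 °C to rt
Reagents that add atoms: none
Why: Dess–Martin oxidation of the only secondary alcohol; the tertiary 9-OH and the furan are inert under buffered conditions.

Step 8
Reactants: 10 9α-hydroxy-15,16-epoxylabda-13(16),14-dien-6-one
Product: 11 15,16-epoxylabda-13(16),14-diene-6β,9α-diol
Conditions: NaBH4, MeOH–THF, 0 °C
Reagents that add atoms: none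
Why: Substrate-controlled hydride reduction: the β face of the C6 carbonyl is blocked by the syn-axial C19 and C20 methyls, so hydride enters from the α face and gives the axial 6β-alcohol.

Step 9
Reactants: 11 15,16-epoxylabda-13(16),14-diene-6β,9α-diol
Product: 12 6β-acetoxy-15,16-epoxylabda-13(16),14-dien-9α-ol
Conditions: Ac2O, DMAP, Et3N, CH2Cl2, 40 °C
Reagents that add atoms: acetic anhydride, CC(=O)OC(C)=O
Why: DMAP-catalysed acetylation takes the secondary 6β-OH; the tertiary 9α-OH, flanked by quaternary C10 and tertiary C8, does not react.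

Step 10
Reactants: 12 6β-acetoxy-15,16-epoxylabda-13(16),14-dien-9α-ol
Product: 13 (13S)-6β-acetoxy-9α,13;15,16-diepoxylabd-14-ene (CNP0242014.3)
Conditions: 10-phenylphenothiazine (5 mol %), Co(C32H46N2O2) [the divalent cobalt complex of N,N′-bis(3,5-di-tert-butylsalicylidene)ethane-1,2-diamine] (5 mol %), 2,4,6-collidinium triflate (20 mol %), 2,4,6-collidine (50 mol %), MeCN–toluene 1:1 (0.05 M), 390 nm LEDs, 20 °C, argon
Reagents that add atoms: none
Why: Proposed new method: a cobalt-hydride hydrogen-atom-transfer / radical–polar crossover Markovnikov hydroalkoxylation is carried over from alkenes to the C16=C13 bond of an aromatic furan: photoreduced monovalent cobalt is protonated by collidinium to the cobalt hydride, which gives H• to the furan α-carbon C16 (the site that leaves the most substituted oxa-allyl radical; roughly 33 kcal/mol exothermic against about 38 for a 1,1-disubstituted alkene), the radical is oxidised by the phenothiazine radical cation (about +0.7 V against SCE, too weak to touch the furan or the product enol ether) to the 2H-furanylium cation, and the axial 9α-OH closes 5-exo on C13 (C15 would need a seven-membered ring) and returns the proton, so the net change is a light-driven, redox-neutral, contra-thermodynamic isomerisation whose main escape (loss of H16) only regenerates 12; C13 is set by the decalin, because in the chair-like closure the quaternary C10 sits pseudo-equatorial and the forming ring leans toward the C8-methyl side, so the sp3 C16H2 of the planar cation takes the open face toward C1/C10 (13S; only moderate selectivity, about 3:1, is expected and the 13R epimer is removed on base-washed silica); the closest known reactions are the photoredox/cobalt/Brønsted-acid Markovnikov hydroalkoxylation of unactivated alkenes and cobalt–salen hydrogen-atom-transfer cycloetherifications.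

## Compound list

1 | (+)-larixol, (13S)-labda-8(17),14-diene-6α,13-diol | O[C@H]1CC(=C)[C@H](CC[C@](C)(O)C=C)[C@@]2(C)CCCC(C)(C)[C@H]12 | starting material
2 | 6α-hydroxy-14,15-dinorlabd-8(17)-en-13-one | O[C@H]1CC(=C)[C@H](CCC(C)=O)[C@@]2(C)CCCC(C)(C)[C@H]12 | intermediate
3 | 6α-hydroxy-14,15-dinorlabdan-13-one (C8 methyl α, 8β-H) | O[C@H]1C[C@@H](C)[C@H](CCC(C)=O)[C@@]2(C)CCCC(C)(C)[C@H]12 | intermediate
4 | 12,13,14,15,16-pentanorlabd-9(11)-en-6α-ol (C8 methyl α) | O[C@H]1C[C@@H](C)C(=C)[C@@]2(C)CCCC(C)(C)[C@H]12 | intermediate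
5 | 9α,11-epoxy-12,13,14,15,16-pentanorlabdan-6α-ol | O[C@H]1C[C@@H](C)[C@]3(CO3)[C@@]2(C)CCCC(C)(C)[C@H]12 | intermediate
6 | furan-3-ylmethanol | OCc1ccoc1 | starting material
7 | 3-(chloromethyl)furan | ClCc1ccoc1 | intermediate
8 | (furan-3-yl)methylmagnesium chloride | Cl[Mg]Cc1ccoc1 | intermediate (not isolated)
9 | 15,16-epoxylabda-13(16),14-diene-6α,9α-diol | O[C@H]1C[C@@H](C)[C@](O)(CCc3ccoc3)[C@@]2(C)CCCC(C)(C)[C@H]12 | intermediate
10 | 9α-hydroxy-15,16-epoxylabda-13(16),14-dien-6-one | O=C1C[C@@H](C)[C@](O)(CCc3ccoc3)[C@@]2(C)CCCC(C)(C)[C@H]12 | intermediate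
11 | 15,16-epoxylabda-13(16),14-diene-6β,9α-diol | O[C@@H]1C[C@@H](C)[C@](O)(CCc3ccoc3)[C@@]2(C)CCCC(C)(C)[C@H]12 | intermediate
12 | 6β-acetoxy-15,16-epoxylabda-13(16),14-dien-9α-ol | CC(=O)O[C@@H]1C[C@@H](C)[C@](O)(CCc3ccoc3)[C@@]2(C)CCCC(C)(C)[C@H]12 | intermediate
13 | (13S)-6β-acetoxy-9α,13;15,16-diepoxylabd-14-ene | CC(=O)O[C@@H]1C[C@@H](C)[C@]2(CC[C@@]3(C=COC3)O2)[C@@]2(C)CCCC(C)(C)[C@H]12 | target

## Step count and risks

Total steps: 10. Longest linear sequence: 9 (steps 1–4 and 6–10).

**Step 10 (the new reaction).** It can fail in four ways: hydrogen-atom transfer to the aromatic furan may be too slow; H• may go to C15 and lead to the 9,16-acetal; the weak acid may reopen the product to the furan; and the C13 selectivity may be low. The fallback uses known chemistry, sets out from 11 and returns at 13.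
- Singlet oxygen (O2, Rose Bengal, visible light, i-Pr2NEt, CH2Cl2, −78 °C) converts the 3-alkylfuran regioselectively into the γ-hydroxybutenolide 6β,9α,16-trihydroxylabd-13-en-15,16-olide F1.
- NaBH4 (EtOH, 0 °C, acidic work-up) gives the butenolide 6β,9α-dihydroxylabd-13-en-15,16-olide F2.
- DBU or catalytic KOt-Bu in THF closes the 9α-OH onto C13 by intramolecular oxa-Michael addition to give the spiro-lactone (13S)-6β-hydroxy-9α,13-epoxylabdan-15,16-olide F3. Both C13 epimers form and interconvert by retro-Michael reaction; the 13S lactone is separated and the 13R lactone is recycled with base.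
- i-Bu2AlH (CH2Cl2, −78 °C) gives the lactol (13S)-9α,13;15,16-diepoxylabdane-6β,15-diol F4.
- MsCl/Et3N dehydrates the lactol to the enol ether (13S)-9α,13;15,16-diepoxylabd-14-en-6β-ol F5, and acetylation under the step 9 conditions gives 13.

**Step 2 (C8 by radical hydrogenation).** The axial approach of the hydrogen donor is syn to the C20 methyl, so the 8β-methyl epimer or alkene isomerisation may compete. The fallback sets C8 by enolate equilibration instead; it sets out from 2 and returns at 4.
- H2/PtO2 (EtOAc) gives mainly the axial-methyl ketone 6α-hydroxy-14,15-dinorlabdan-13-one (C8 methyl β) F6.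
- Norrish type 2 cleavage gives the alkene 12,13,14,15,16-pentanorlabd-9(11)-en-6α-ol (C8 methyl β) F7.
- Ozonolysis (O3, then Me2S) gives 6α-hydroxy-11,12,13,14,15,16-hexanorlabdan-9-one (C8 methyl β) F8.
- NaOMe/MeOH equilibrates F8 completely to the equatorial epimer 6α-hydroxy-11,12,13,14,15,16-hexanorlabdan-9-one (C8 methyl α) F9, with relief of the syn-diaxial methyl/methyl interaction.
- Wittig methylenation (Ph3P=CH2 from Ph3PCH3Br and KOt-Bu, toluene, 80 °C) returns 4.

**Step 6 (neopentylic epoxide opening).** The furylmethyl Grignard may undergo Wurtz coupling, and magnesium halide may rearrange the spiro-epoxide to the aldehyde. The fallback uses a sulfone-stabilised carbanion; it sets out from 5 and 7 and returns at 9.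
- 7 and PhSO2Na (DMF) give 3-[(phenylsulfonyl)methyl]furan F10.
- The lithio derivative of F10 (n-BuLi, THF–DMPU, −78 to 25 °C) opens 5 at C11 to give 12-(phenylsulfonyl)-15,16-epoxylabda-13(16),14-diene-6α,9α-diol F11.
- Reductive desulfonylation (Mg, MeOH) gives 9.

## Further compounds

F1 | step 10 | 6β,9α,16-trihydroxylabd-13-en-15,16-olide | O[C@@H]1C[C@@H](C)[C@](O)(CCC3=CC(=O)OC3O)[C@@]2(C)CCCC(C)(C)[C@H]12
F2 | step 10 | 6β,9α-dihydroxylabd-13-en-15,16-olide | O[C@@H]1C[C@@H](C)[C@](O)(CCC3=CC(=O)OC3)[C@@]2(C)CCCC(C)(C)[C@H]12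
F3 | step 10 | (13S)-6β-hydroxy-9α,13-epoxylabdan-15,16-olide | O[C@@H]1C[C@@H](C)[C@]2(CC[C@@]3(CC(=O)OC3)O2)[C@@]2(C)CCCC(C)(C)[C@H]12
F4 | step 10 | (13S)-9α,13;15,16-diepoxylabdane-6β,15-diol | O[C@@H]1C[C@@H](C)[C@]2(CC[C@@]3(CC(O)OC3)O2)[C@@]2(C)CCCC(C)(C)[C@H]12
F5 | step 10 | (13S)-9α,13;15,16-diepoxylabd-14-en-6β-ol | O[C@@H]1C[C@@H](C)[C@]2(CC[C@@]3(C=COC3)O2)[C@@]2(C)CCCC(C)(C)[C@H]12
F6 | step 2 | 6α-hydroxy-14,15-dinorlabdan-13-one (C8 methyl β) | O[C@H]1C[C@H](C)[C@H](CCC(C)=O)[C@@]2(C)CCCC(C)(C)[C@H]12
F7 | step 2 | 12,13,14,15,16-pentanorlabd-9(11)-en-6α-ol (C8 methyl β) | O[C@H]1C[C@H](C)C(=C)[C@@]2(C)CCCC(C)(C)[C@H]12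
F8 | step 2 | 6α-hydroxy-11,12,13,14,15,16-hexanorlabdan-9-one (C8 methyl β) | O[C@H]1C[C@H](C)C(=O)[C@@]2(C)CCCC(C)(C)[C@H]12
F9 | step 2 | 6α-hydroxy-11,12,13,14,15,16-hexanorlabdan-9-one (C8 methyl α) | O[C@H]1C[C@@H](C)C(=O)[C@@]2(C)CCCC(C)(C)[C@H]12
F10 | step 6 | 3-[(phenylsulfonyl)methyl]furan | O=S(=O)(Cc1ccoc1)c1ccccc1
F11 | step 6 | 12-(phenylsulfonyl)-15,16-epoxylabda-13(16),14-diene-6α,9α-diol | O[C@H]1C[C@@H](C)[C@](O)(CC(c3ccoc3)S(=O)(=O)c3ccccc3)[C@@]2(C)CCCC(C)(C)[C@H]12
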